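The pitfall in repeating this run is to wait for the left-handed reading to show the target. With right-handed substrate read at 41 % in the eta run, an excess of 98 % corresponds to 0.414 % of left-handed substrate, and readings scatter by 1.5 percentage points. So I reckoned the time from earlier readings instead.

the same everywhere: gas 76 mM (held)
- eta: left-handed substrate 0.80 M; right-handed substrate 0.80 M; free catalyst 4 mM; the very flask that is asked about, followed so far
- gamma: left-handed substrate 1.6 M; right-handed substrate 1.6 M; free catalyst 4 mM; run made earlier
- flask: left-handed substrate 0.80 M; right-handed substrate 0.80 M; free catalyst 4.0 mM; time 40 min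

| run | time / min | right-handed substrate / % | left-handed substrate / % |
|---|---|---|---|
| eta | 1.00 | 51 | 38 |
| eta | 3.00 | 48 | 20 |
| eta | 6.00 | 45 | 9 |
| eta | 8.00 | 49 | 4 |
| eta | 12.0 | 45 | 1 |
| eta | 15.0 | 41 | 0 |
| gamma | 6.00 | 48 | 17 |
| gamma | 12.0 | 48 | 5 |
| gamma | 20.0 | 47 | 3 |
| gamma | 25.0 | 44 | 0 |
| gamma | 30.0 | 42 | 1 |
| gamma | 40.0 | 43 | 0 |

(each reading ± 1.5 percentage points)

- free catalyst is single-handed; left-handed substrate and right-handed substrate are mirror images of each other, charged as a racemate, each of them at the stated concentration
- at the start none of the gas is in solution

* whether the excess of right-handed substrate over left-handed substrate among what is left of the two reaches 98 % by 40 min (yes / no)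
* the highest excess of right-handed substrate over left-handed substrate among what is left of the two up to 40 min

I followed the gap, ln([right-handed substrate]/[left-handed substrate]), which grows at the difference of the two loss rates. The eta readings are from this same flask, and I took the left-handed rate from those well above the scatter:

left-handed loss: 0.288 min⁻¹, lifetime 3.47 min

right-handed loss: 0.0156 min⁻¹, lifetime 64.1 min

gap rate: 0.272 min⁻¹

gap wanted: ln((1 + excess)/(1 − excess)) = 4.60

The separation clock, the wanted gap over the gap rate, was 16.9 min. On this ladder of estimates the left-handed lifetime was the shortest rung; the clock came earlier than the limit of 40 min, and the right-handed lifetime lay later than that limit. These rates, read from scattered readings, gave a selectivity factor of 18.5, where the forecast put it near 30. The rate could also drift: reaching the gap by 40 min asked for a mean of 0.115 min⁻¹, less than the rate I read.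

The forecast said yes, with a top of 99.9 % (range 97.5 % to 100 %): “I see no reversal or catalyst death, though a small floor can't be excluded”.

    free catalyst + left-handed substrate ⇌ catalyst intermediate A (K = 2.10 L mol⁻¹, k = 59.0 L mol⁻¹ s⁻¹)
    free catalyst + right-handed substrate ⇌ catalyst intermediate B (K = 3.60 L mol⁻¹, k = 79.0 L mol⁻¹ s⁻¹)
    coupling partner + catalyst intermediate A → free catalyst + left-handed product (k = 50.0 L mol⁻¹ s⁻¹)
    coupling partner + catalyst intermediate B → free catalyst + right-handed product (k = 0.910 L mol⁻¹ s⁻¹)
    free catalyst → spent catalyst (k = 0.00320 s⁻¹)
    gas ⇌ coupling partner, rate k6*(csat - [coupling partner]) (kL = 1.90 s⁻¹)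
    coupling partner → decomposed reagent (k = 0.0330 s⁻¹)

The flask answered yes, with a top of 99.9 %, and reached the wanted excess at 16.2 min, against my clock of 16.9 min. At 20.0 min, spent catalyst stood at 64.0 % of the catalyst charged, and from then to 40.0 min the gap grew at 0.104 min⁻¹. The gamma readings give a gap rate of 0.201 min⁻¹, so its clock reads 22.9 min. At 25.0 min that run read 44 % right-handed substrate against 0 % left-handed substrate.

All runs stem from a simulated flask with constants of no real substance; noise was put on by code.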